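## Analysis of the target

Target 27 is a monocyclic elemane. Ring atoms are numbered C1 (quaternary: methyl, vinyl), C2, C3, C4 (seven-carbon side chain), C5 and C6 (isopropenyl). The ring stereocentres are 1R, 4S and 6R. Vinyl and isopropenyl are trans, and the C1 methyl, the C6 isopropenyl and the C4 side chain lie on one face, so in the chair the methyl is axial and every other carbon substituent equatorial. This is the mirror-image ring of the common (−)-β-elemene series.

The side chain is a (Z)-trisubstituted alkene whose ring-bearing carbon also carries CH2OAc. It continues through one CH2 to an (R)-acetoxy carbinol and a free tertiary alcohol. That carbinol is four bonds from C4 and cannot be controlled from the ring.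

Sensitive elements are the three terminal alkenes (no hydrogenation, no strong electrophiles), the 1,2-dialkenylcyclohexane (Cope-active on strong heating), the ionisable allylic acetate, and the secondary acetate beside a free tertiary hydroxyl.

The main difficulty is the vicinal quaternary/tertiary pair C1/C6, which carries two different alkenyl groups in a ring without a heteroatom handle. The Z-alkene and the remote carbinol are a second, independent problem.

The strategy rests on two features. Vinyl on C1 and isopropenyl on C6 form a 1,5-diene across the C1–C6 bond, which is what results when two allyl units are joined at their substituted ends. C4 with its branched three-carbon attachment is the stereocentre of (S)-limonene 1, with one isopropenyl methyl oxidised.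

## Retrosynthetic reasoning

**27 to 26.** The two acetate C–O bonds are cut last. Triol 26 has a primary allylic, a secondary and a tertiary hydroxyl, and the forward acylation only has to leave the tertiary one alone.

**26 to 25.** The primary allylic carbon and the carbinol oxygen of 26 are traced back to the carbonyl carbon and ring oxygen of unsaturated lactone 25. The Z geometry then becomes a property of a six-membered ring instead of a selectivity problem. The forward step is a 1,2-selective hydride reduction.

**25 to 24.** The ring alkene of 25 is cut, giving the 2-substituted acrylate 24 of a homoallylic alcohol. The forward ring-closing metathesis has to engage a hindered, electron-poor 1,1-disubstituted alkene; the six-membered ring size and the absence of any competing small ring help.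

**24 to 19 and 22; 22 to 21 to 20.** The ester C–O bond separates acid 19 from diol 22. Diol 22 comes from glycidate 20 by epoxide opening with a vinyl nucleophile at the CH2 terminus (21), then double methyl addition to the ester. Opening the epoxide while the neighbour is still an ester avoids the epoxide migration expected for a terminal epoxide beside a tertiary alkoxide; this is why the glycerate acetonide was not used. The carbinol configuration comes from the chiral pool and is never touched.

**19 to 18 to 17 to 16.** The carboxyl of 19 is carried as a silyl-protected allylic alcohol. An acrylate would not survive the hydride steps, and a silyl ether is not ionised by zerovalent palladium. tert-Butyldiphenylsilyl is chosen over tert-butyldimethylsilyl because the group must pass an acidic periodate cleavage.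

**16 to 14 (key disconnection).** The C1–C6 bond is cut. Both ends are allylic, so the ring opens to an acyclic chain with an (E)-allylic carbonate at one end and an (E)-allylboronate at the other, compound 14, whose only stereocentre is C4. Forward, palladium has to hold both allyl groups (15) and couple them at their substituted termini. One bond, one ring and two stereocentres are formed, and methyl, vinyl and isopropenyl all appear in final form. Cutting anywhere else in the ring would separate these groups from the event that sets their stereochemistry.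

**14 to 13 to 12 to 10.** The carbonate must be made last, because any palladium-based borylation would ionise it. The boronate must be made after the ketone has gone, because an allylboronate would add to a tethered ketone. The order is therefore fixed: borylation of the boronate-side carbonate with 11 in the presence of the enoate (12), hydride reduction of the enoate (13), then acylation (14).

**10 to 9 to 8 to 7.** Two enoates at the chain ends could not be told apart by a hydride. The aldehyde carbon of 7 is therefore taken directly to the alcohol oxidation level by a chromium-mediated isopropenyl addition, which ignores the ketone (8). The branched carbonate 9 gives the same π-allyl as a linear one. Only then is the methyl ketone olefinated (10).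

**7 to 6 to 5 to 4 to 1.** Cleaving the ring alkene of limonene gives the two carbonyls at the right distances from C4: one CH2 to the aldehyde, two CH2 to the methyl ketone. The allylic oxygen is introduced first, by metalation of the isopropenyl methyl of 1. Selenium-based allylic oxidation was set aside because in this ring system it also attacks the C4 methine. Ring epoxidation and cleavage follow once the alcohol is silylated.

## Alternatives that were turned down

**Alternative 1:** The ring is cut at C1–C2 and C5–C6 into 2-silyloxydiene A1 and the formyl-activated enoate A2. A chiral cationic oxazaborolidine bound to the formyl group would give cyclohexene A3, with the formyl-bearing quaternary carbon as C1 and the ester carbon as C6, trans as the E-alkene of A2 dictates.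
- For it: one catalytic step builds the ring and the vicinal pair with absolute control, and the regiochemistry (silyloxy carbon para to the quaternary carbon) is dependable. On precedent for the ring-forming event it is clearly stronger than the chosen closure.
- Against it here: A3 has none of the three appendages at the final oxidation level. Formyl must become vinyl and the ester isopropenyl. The enol-ether carbon must become the C4 stereocentre with a branched three-carbon unit cis to the methyl, in a ring that by then has two alkenes. The cycloaddition does not set that third stereocentre.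
- Comparison: the chosen route takes C4 from 1 and delivers methyl, vinyl and isopropenyl in the bond-forming step, with no redox work on the ring; the price is an unprecedented key step.

**Alternative 2:** The side chain is cut between the allylic CH2 and the carbinol carbon, and at a latent C–O bond. Diene A4 (the elemane ring on C2 of a 1-methoxybutadiene, methoxy trans to the vinyl arm) and α-silyloxy aldehyde A5 would combine under a chiral Lewis acid to acetal A6. Hydrolysis and reduction would lead to 26.
- For it: the (R)-carbinol and the Z-alkene are fixed in one convergent catalytic step. On these two elements it is as strong as the ester/metathesis sequence used here, probably shorter, and needs no chiral C3 building block.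
- Against it here: it says nothing about C1/C6, since the ring must exist before A4 can be made. A4 needs control of enol-ether geometry and carries a bulky secondary alkyl group. A5 is α-quaternary and unactivated, a poor partner for a singly oxygenated diene.
- Comparison: the chosen route spends its key step on the ring and takes the carbinol from the chiral pool, where no selectivity question arises.

**Alternative 3:** The trisubstituted alkene is cut: acrylate A7 (the same structure as 24) would close by metathesis to lactone A8 (the same structure as 25).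
- For it: a known reaction type; the ring enforces Z; the carbinol comes from the chiral pool. On reliability it is stronger than the chosen key step, and it is used here as steps 17 and 18.
- Against it as the leading idea: it forms no ring stereocentre, so the elemane acid 19 would still have to be made by some other means, and the route's strategic step would sit on the easier of the two problems.
- Comparison: the chosen route keeps this closure as its end game and adds a direct answer for C1/C6.

Key step: step 11

Remark on the chemistry: in 8, 9 and 10 the new carbinol carbon is a mixture of epimers and is left undefined; it is destroyed on ionisation in step 8.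
Remark on the chemistry: after step 11 all operations are kept below about 100 °C, well under the Cope threshold of the 1,2-dialkenylcyclohexane.

## Route

Step 1
Reactants: 1 (S)-(−)-limonene
Product: 4 2-[(1S)-4-methylcyclohex-3-en-1-yl]prop-2-en-1-ol, via 10-lithiolimonene 2 (not isolated), via dimethyl allylboronate 3 (not isolated)
Conditions: n-BuLi, TMEDA, hexane, rt; B(OMe)3, THF, −78 °C → rt; H2O2, NaOH (aq), 0 °C
Reagents that add atoms: hydrogen peroxide, OO
Why: Allylic lithiation of limonene by n-BuLi·TMEDA takes place at the isopropenyl methyl and gives a symmetric 2-substituted allyl anion that leaves C4 untouched; borylation and oxidative C–B to C–O migration then give the primary allylic alcohol with the ring alkene intact.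

Step 2
Reactants: 4 2-[(1S)-4-methylcyclohex-3-en-1-yl]prop-2-en-1-ol
Product: 5 tert-butyl({2-[(1S)-4-methylcyclohex-3-en-1-yl]prop-2-en-1-yl}oxy)diphenylsilane
Conditions: TBDPSCl, imidazole, DMF, 0 °C → rt
Reagents that add atoms: tert-butyl(chloro)diphenylsilane, CC(C)(C)[Si](Cl)(c1ccccc1)c1ccccc1
Why: Standard silylation of a primary alcohol; the diphenyl-tert-butylsilyl ether withstands the acidic cleavage of step 4, both hydride reductions and zerovalent palladium.

Step 3
Reactants: 5 tert-butyl({2-[(1S)-4-methylcyclohex-3-en-1-yl]prop-2-en-1-yl}oxy)diphenylsilane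
Product: 6 tert-butyl({2-[(4S)-1-methyl-7-oxabicyclo[4.1.0]heptan-4-yl]prop-2-en-1-yl}oxy)diphenylsilane (mixture of epoxide diastereomers)
Conditions: mCPBA, NaHCO3, CH2Cl2, 0 °C
Reagents that add atoms: 3-chloroperbenzoic acid, OOC(=O)c1cccc(Cl)c1
Why: Prilezhaev epoxidation; the trisubstituted ring alkene is the more electron-rich, while the other is 1,1-disubstituted and deactivated by the allylic oxygen. Both epoxide diastereomers converge in step 4.

Step 4
Reactants: 6 tert-butyl({2-[(4S)-1-methyl-7-oxabicyclo[4.1.0]heptan-4-yl]prop-2-en-1-yl}oxy)diphenylsilane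
Product: 7 (3S)-3-{3-[(tert-butyldiphenylsilyl)oxy]prop-1-en-2-yl}-6-oxoheptanal
Conditions: H5IO6, THF/H2O, 0 °C
Reagents that add atoms: water, O
Why: Acid-promoted opening of the epoxide to the diol and periodate glycol cleavage (Malaprade reaction) in one flask. The stereocentre is β to the aldehyde and not enolisable. The keto aldehyde is used at once, because 6-oxoheptanals are prone to intramolecular aldol condensation.

Step 5
Reactants: 7 (3S)-3-{3-[(tert-butyldiphenylsilyl)oxy]prop-1-en-2-yl}-6-oxoheptanal
Product: 8 (5S)-5-{3-[(tert-butyldiphenylsilyl)oxy]prop-1-en-2-yl}-7-hydroxy-8-methylnon-8-en-2-one (epimers at C7)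
Conditions: 2-bromopropene, CrCl2 (4 equiv), NiCl2 (1 mol %), DMF, rt
Reagents that add atoms: 2-bromopropene, CC(Br)=C
Why: Nozaki–Hiyama–Kishi reaction; alkenylchromium reagents add to aldehydes and leave ketones alone, so the two chain ends are differentiated in one step under non-basic conditions. The new carbinol centre is uncontrolled and does not matter.

Step 6
Reactants: 8 (5S)-5-{3-[(tert-butyldiphenylsilyl)oxy]prop-1-en-2-yl}-7-hydroxy-8-methylnon-8-en-2-one
Product: 9 (5S)-5-{3-[(tert-butyldiphenylsilyl)oxy]prop-1-en-2-yl}-2-methyl-8-oxonon-1-en-3-yl methyl carbonate (epimers at C3)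
Conditions: ClCO2Me, pyridine, DMAP (cat.), CH2Cl2, 0 °C
Reagents that add atoms: methyl chloroformate, COC(Cl)=O
Why: Acylation of the secondary allylic alcohol gives the leaving group for step 8; it is inert to the phosphonate anion of step 7 when no palladium is present.

Step 7
Reactants: 9 (5S)-5-{3-[(tert-butyldiphenylsilyl)oxy]prop-1-en-2-yl}-2-methyl-8-oxonon-1-en-3-yl methyl carbonate
Product: 10 ethyl (2E,6S)-6-{3-[(tert-butyldiphenylsilyl)oxy]prop-1-en-2-yl}-8-[(methoxycarbonyl)oxy]-3,9-dimethyldeca-2,9-dienoate (epimers at C8)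
Conditions: (EtO)2P(O)CH2CO2Et, NaH, THF, 0 °C → rt
Reagents that add atoms: triethyl phosphonoacetate, CCOC(=O)CP(=O)(OCC)OCC
Why: Horner–Wadsworth–Emmons olefination of the methyl ketone; the E isomer (ester trans to the chain) is expected to predominate under thermodynamic control. The minor Z isomer is best removed after step 8 or 9, once the carbinol epimers have merged.

Step 8
Reactants: 10 ethyl (2E,6S)-6-{3-[(tert-butyldiphenylsilyl)oxy]prop-1-en-2-yl}-8-[(methoxycarbonyl)oxy]-3,9-dimethyldeca-2,9-dienoate; 11 bis(pinacolato)diboron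
Product: 12 ethyl (2E,6S,8E)-6-{3-[(tert-butyldiphenylsilyl)oxy]prop-1-en-2-yl}-3,9-dimethyl-10-(4,4,5,5-tetramethyl-1,3,2-dioxaborolan-2-yl)deca-2,8-dienoate
Conditions: Pd2(dba)3 (2.5 mol %), 11 (1.2 equiv), DMSO, 50 °C
Reagents that add atoms: none
Why: Miyaura-type allylic borylation; zerovalent palladium ionises the carbonate with loss of CO2, the methoxide activates the diboron, and C–B bond formation occurs at the unsubstituted allyl terminus. The 2-methyl-substituted π-allyl is expected to favour the syn arrangement and hence the E alkene; the enoate and the allylic silyl ether are not ionised.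

Step 9
Reactants: 12 ethyl (2E,6S,8E)-6-{3-[(tert-butyldiphenylsilyl)oxy]prop-1-en-2-yl}-3,9-dimethyl-10-(4,4,5,5-tetramethyl-1,3,2-dioxaborolan-2-yl)deca-2,8-dienoate
Product: 13 (2E,6S,8E)-6-{3-[(tert-butyldiphenylsilyl)oxy]prop-1-en-2-yl}-3,9-dimethyl-10-(4,4,5,5-tetramethyl-1,3,2-dioxaborolan-2-yl)deca-2,8-dien-1-ol
Conditions: i-Bu2AlH (2.3 equiv), CH2Cl2, −78 °C; potassium sodium tartrate (aq)
Reagents that add atoms: none
Why: 1,2-Reduction of the enoate to the allylic alcohol. At −78 °C the pinacol boronate is neither reduced nor fast enough to allylate the transient aluminium hemiacetal, which would need an eight-membered ring within the molecule.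

Step 10
Reactants: 13 (2E,6S,8E)-6-{3-[(tert-butyldiphenylsilyl)oxy]prop-1-en-2-yl}-3,9-dimethyl-10-(4,4,5,5-tetramethyl-1,3,2-dioxaborolan-2-yl)deca-2,8-dien-1-ol
Product: 14 (2E,6S,8E)-6-{3-[(tert-butyldiphenylsilyl)oxy]prop-1-en-2-yl}-3,9-dimethyl-10-(4,4,5,5-tetramethyl-1,3,2-dioxaborolan-2-yl)deca-2,8-dien-1-yl methyl carbonate
Conditions: ClCO2Me, pyridine, CH2Cl2, 0 °C
Reagents that add atoms: methyl chloroformate, COC(Cl)=O
Why: Acylation of the primary allylic alcohol; the allylboronate is stable to pyridine and chloroformate, and the electrophilic end is installed only now, when no further palladium step stands between it and the key step.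

Step 11
Reactants: 14 (2E,6S,8E)-6-{3-[(tert-butyldiphenylsilyl)oxy]prop-1-en-2-yl}-3,9-dimethyl-10-(4,4,5,5-tetramethyl-1,3,2-dioxaborolan-2-yl)deca-2,8-dien-1-yl methyl carbonate
Product: 16 tert-butyl({2-[(1S,3R,4R)-4-ethenyl-4-methyl-3-(prop-1-en-2-yl)cyclohexyl]prop-2-en-1-yl}oxy)diphenylsilane, via bis-allyl palladacycle 15 (not isolated)
Conditions: Pd2(dba)3 (5 mol %), 1,2-bis(diphenylphosphino)benzene (12 mol %), THF, 60 °C, slow addition of 14 to 0.005 M; matched enantiomer of MeO-furyl-BIPHEP in reserve
Reagents that add atoms: none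
Why: Proposed new method: zerovalent palladium ionises the primary (E)-allylic carbonate of 14 with loss of CO2, and the methoxide set free activates the tethered allylboronate, whose allyl group passes to palladium to give the eleven-membered bis(η1-allyl)palladacycle 15 with the metal on both CH2 termini. The small-bite-angle bisphosphine favours 3,3′-reductive elimination through a seven-membered transition state, which joins the methyl-bearing terminus of one allyl unit to the CH terminus of the other (C1–C6) and turns both π bonds out of the new ring as vinyl and isopropenyl. The closest known reaction is the intermolecular, branched-selective palladium-catalysed coupling of allylboronates with allylic carbonates, which builds such vicinal tertiary/quaternary 1,5-dienes; the ring-closing version on a tethered pair is not established. The cyclohexane closes in a 6-exo sense at both allyl units. C1 and C6 are set relative to each other by the chair-like arrangement of the two (E)-allyl units, which places the C1 methyl and the C6 hydrogen anti (vinyl trans to isopropenyl). They are set relative to C4 by the equatorial preference of the large C4 substituent in that chair, which puts methyl, isopropenyl and the C4 branch on one face. The step needs 3,3′ coupling over 1,1′ or 1,3′ coupling and ring closure over oligomerisation: ligand bite angle, the strain of the eight- and ten-membered alternatives and high dilution should secure this, and a ten-membered 1,1′ product would converge on 16 by Cope rearrangement on heating. π–σ–π isomerisation on palladium is expected to erase residual Z content at the boronate-derived allyl unit.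

Step 12
Reactants: 16 tert-butyl({2-[(1S,3R,4R)-4-ethenyl-4-methyl-3-(prop-1-en-2-yl)cyclohexyl]prop-2-en-1-yl}oxy)diphenylsilane
Product: 17 2-[(1S,3R,4R)-4-ethenyl-4-methyl-3-(prop-1-en-2-yl)cyclohexyl]prop-2-en-1-ol
Conditions: Bu4NF, THF, 0 °C → rt
Reagents that add atoms: none
Why: Fluoride cleavage of the silyl ether; nothing else in the hydrocarbon is fluoride- or base-sensitive.

Step 13
Reactants: 17 2-[(1S,3R,4R)-4-ethenyl-4-methyl-3-(prop-1-en-2-yl)cyclohexyl]prop-2-en-1-ol
Product: 18 2-[(1S,3R,4R)-4-ethenyl-4-methyl-3-(prop-1-en-2-yl)cyclohexyl]prop-2-enal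
Conditions: MnO2, CH2Cl2, rt
Reagents that add atoms: none
Why: Selective oxidation of an allylic alcohol under neutral conditions, which avoids migration of the methylene double bond towards C4.

Step 14
Reactants: 18 2-[(1S,3R,4R)-4-ethenyl-4-methyl-3-(prop-1-en-2-yl)cyclohexyl]prop-2-enal
Product: 19 2-[(1S,3R,4R)-4-ethenyl-4-methyl-3-(prop-1-en-2-yl)cyclohexyl]prop-2-enoic acid
Conditions: NaClO2, NaH2PO4, 2-methyl-2-butene (excess), t-BuOH/H2O, 0 °C → rt
Reagents that add atoms: sodium chlorite, [Na+].[O-]Cl=O
Why: Pinnick oxidation of the enal; the large excess of scavenger alkene protects the vinyl and isopropenyl groups from hypochlorous acid.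

Step 15
Reactants: 20 methyl (2R)-oxirane-2-carboxylate
Product: 21 methyl (2R)-2-hydroxypent-4-enoate
Conditions: vinylMgBr, CuI (10 mol %), THF, −78 → −40 °C
Reagents that add atoms: vinylmagnesium bromide, C=C[Mg]Br
Why: Copper-catalysed epoxide opening at the unsubstituted carbon, faster at low temperature than addition to the ester; the stereocentre is not involved.

Step 16
Reactants: 21 methyl (2R)-2-hydroxypent-4-enoate
Product: 22 (3R)-2-methylhex-5-ene-2,3-diol
Conditions: MeMgBr (3.5 equiv), THF, 0 °C → rt
Reagents that add atoms: methylmagnesium bromide, C[Mg]Br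
Why: Double Grignard addition to the ester after deprotonation of the hydroxyl; the magnesium alkoxide protects the α-centre from enolisation.

Step 17
Reactants: 19 2-[(1S,3R,4R)-4-ethenyl-4-methyl-3-(prop-1-en-2-yl)cyclohexyl]prop-2-enoic acid; 22 (3R)-2-methylhex-5-ene-2,3-diol
Product: 24 (3R)-2-hydroxy-2-methylhex-5-en-3-yl 2-[(1S,3R,4R)-4-ethenyl-4-methyl-3-(prop-1-en-2-yl)cyclohexyl]prop-2-enoate, via mixed anhydride 23 (not isolated)
Conditions: 2,4,6-Cl3C6H2COCl, Et3N, THF, rt; then 22, DMAP, toluene, rt
Reagents that add atoms: none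
Why: Yamaguchi esterification, suited to a hindered acid and a hindered secondary alcohol; the tertiary hydroxyl of 22 does not acylate, so no protection is needed.

Step 18
Reactants: 24 (3R)-2-hydroxy-2-methylhex-5-en-3-yl 2-[(1S,3R,4R)-4-ethenyl-4-methyl-3-(prop-1-en-2-yl)cyclohexyl]prop-2-enoate
Product: 25 (6R)-3-[(1S,3R,4R)-4-ethenyl-4-methyl-3-(prop-1-en-2-yl)cyclohexyl]-6-(2-hydroxypropan-2-yl)-5,6-dihydro-2H-pyran-2-one
Conditions: second-generation Hoveyda–Grubbs catalyst (10 mol %), toluene, 80 °C, 0.005 M
Reagents that add atoms: none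
Why: Ring-closing metathesis; the catalyst loads on the unhindered terminal alkene and closes the six-membered ring onto the acrylate. The ring's vinyl (neopentyl-type) and isopropenyl groups could only give ten- or eleven-membered rings. The endocyclic alkene is necessarily Z with respect to carbonyl carbon and CH2.

Step 19
Reactants: 25 (6R)-3-[(1S,3R,4R)-4-ethenyl-4-methyl-3-(prop-1-en-2-yl)cyclohexyl]-6-(2-hydroxypropan-2-yl)-5,6-dihydro-2H-pyran-2-one
Product: 26 (2Z,5R)-2-[(1S,3R,4R)-4-ethenyl-4-methyl-3-(prop-1-en-2-yl)cyclohexyl]-6-methylhept-2-ene-1,5,6-triol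
Conditions: i-Bu2AlH (6 equiv), CH2Cl2, −78 → 0 °C; potassium sodium tartrate (aq)
Reagents that add atoms: none
Why: Exhaustive 1,2-reduction of the unsaturated lactone through the lactol to the ene-diol; the alkene geometry fixed in the ring is kept.

Step 20
Reactants: 26 (2Z,5R)-2-[(1S,3R,4R)-4-ethenyl-4-methyl-3-(prop-1-en-2-yl)cyclohexyl]-6-methylhept-2-ene-1,5,6-triol
Product: 27 (2Z,5R)-2-[(1S,3R,4R)-4-ethenyl-4-methyl-3-(prop-1-en-2-yl)cyclohexyl]-6-hydroxy-6-methylhept-2-ene-1,5-diyl diacetate
Conditions: Ac2O (2.5 equiv), pyridine, DMAP (cat.), CH2Cl2, 0 °C → rt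
Reagents that add atoms: acetic anhydride, CC(=O)OC(C)=O
Why: Acylation of the primary and secondary hydroxyls; the tertiary hydroxyl is expected to stay free with limited anhydride, and no stereocentre is touched.

## Compound list

1 | (S)-(−)-limonene | CC1=CC[C@@H](C(C)=C)CC1 | starting material
2 | 10-lithiolimonene | CC1=CC[C@@H](C(=C)C[Li])CC1 | intermediate
3 | dimethyl {2-[(1S)-4-methylcyclohex-3-en-1-yl]prop-2-en-1-yl}boronate | CC1=CC[C@@H](C(=C)CB(OC)OC)CC1 | intermediate
4 | 2-[(1S)-4-methylcyclohex-3-en-1-yl]prop-2-en-1-ol | CC1=CC[C@@H](C(=C)CO)CC1 | intermediate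
5 | tert-butyl({2-[(1S)-4-methylcyclohex-3-en-1-yl]prop-2-en-1-yl}oxy)diphenylsilane | CC1=CC[C@@H](C(=C)CO[Si](c2ccccc2)(c2ccccc2)C(C)(C)C)CC1 | intermediate
6 | tert-butyl({2-[(4S)-1-methyl-7-oxabicyclo[4.1.0]heptan-4-yl]prop-2-en-1-yl}oxy)diphenylsilane | CC12CC[C@@H](CC1O2)C(=C)CO[Si](c1ccccc1)(c1ccccc1)C(C)(C)C | intermediate
7 | (3S)-3-{3-[(tert-butyldiphenylsilyl)oxy]prop-1-en-2-yl}-6-oxoheptanal | O=CC[C@H](CCC(C)=O)C(=C)CO[Si](c1ccccc1)(c1ccccc1)C(C)(C)C | intermediate
8 | (5S)-5-{3-[(tert-butyldiphenylsilyl)oxy]prop-1-en-2-yl}-7-hydroxy-8-methylnon-8-en-2-one | CC(=C)C(O)C[C@H](CCC(C)=O)C(=C)CO[Si](c1ccccc1)(c1ccccc1)C(C)(C)C | intermediate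
9 | (5S)-5-{3-[(tert-butyldiphenylsilyl)oxy]prop-1-en-2-yl}-2-methyl-8-oxonon-1-en-3-yl methyl carbonate | COC(=O)OC(C[C@H](CCC(C)=O)C(=C)CO[Si](c1ccccc1)(c1ccccc1)C(C)(C)C)C(C)=C | intermediate
10 | ethyl (2E,6S)-6-{3-[(tert-butyldiphenylsilyl)oxy]prop-1-en-2-yl}-8-[(methoxycarbonyl)oxy]-3,9-dimethyldeca-2,9-dienoate | CCOC(=O)/C=C(\C)CC[C@@H](CC(OC(=O)OC)C(C)=C)C(=C)CO[Si](c1ccccc1)(c1ccccc1)C(C)(C)C | intermediate
11 | bis(pinacolato)diboron | CC1(C)OB(OC1(C)C)B1OC(C)(C)C(C)(C)O1 | starting material
12 | ethyl (2E,6S,8E)-6-{3-[(tert-butyldiphenylsilyl)oxy]prop-1-en-2-yl}-3,9-dimethyl-10-(4,4,5,5-tetramethyl-1,3,2-dioxaborolan-2-yl)deca-2,8-dienoate | CCOC(=O)/C=C(\C)CC[C@@H](C/C=C(\C)CB1OC(C)(C)C(C)(C)O1)C(=C)CO[Si](c1ccccc1)(c1ccccc1)C(C)(C)C | intermediate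
13 | (2E,6S,8E)-6-{3-[(tert-butyldiphenylsilyl)oxy]prop-1-en-2-yl}-3,9-dimethyl-10-(4,4,5,5-tetramethyl-1,3,2-dioxaborolan-2-yl)deca-2,8-dien-1-ol | OC/C=C(\C)CC[C@@H](C/C=C(\C)CB1OC(C)(C)C(C)(C)O1)C(=C)CO[Si](c1ccccc1)(c1ccccc1)C(C)(C)C | intermediate
14 | (2E,6S,8E)-6-{3-[(tert-butyldiphenylsilyl)oxy]prop-1-en-2-yl}-3,9-dimethyl-10-(4,4,5,5-tetramethyl-1,3,2-dioxaborolan-2-yl)deca-2,8-dien-1-yl methyl carbonate | COC(=O)OC/C=C(\C)CC[C@@H](C/C=C(\C)CB1OC(C)(C)C(C)(C)O1)C(=C)CO[Si](c1ccccc1)(c1ccccc1)C(C)(C)C | intermediate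
15 | bis(η1-allyl)palladacycle, eleven-membered (bisphosphine on palladium omitted) | [Pd]1C/C=C(\C)CC[C@@H](C/C=C(\C)C1)C(=C)CO[Si](c1ccccc1)(c1ccccc1)C(C)(C)C | intermediate
16 | tert-butyl({2-[(1S,3R,4R)-4-ethenyl-4-methyl-3-(prop-1-en-2-yl)cyclohexyl]prop-2-en-1-yl}oxy)diphenylsilane | C=C[C@@]1(C)CC[C@H](C(=C)CO[Si](c2ccccc2)(c2ccccc2)C(C)(C)C)C[C@@H]1C(C)=C | intermediate
17 | 2-[(1S,3R,4R)-4-ethenyl-4-methyl-3-(prop-1-en-2-yl)cyclohexyl]prop-2-en-1-ol | C=C[C@@]1(C)CC[C@H](C(=C)CO)C[C@@H]1C(C)=C | intermediate
18 | 2-[(1S,3R,4R)-4-ethenyl-4-methyl-3-(prop-1-en-2-yl)cyclohexyl]prop-2-enal | C=C[C@@]1(C)CC[C@H](C(=C)C=O)C[C@@H]1C(C)=C | intermediate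
19 | 2-[(1S,3R,4R)-4-ethenyl-4-methyl-3-(prop-1-en-2-yl)cyclohexyl]prop-2-enoic acid | C=C[C@@]1(C)CC[C@H](C(=C)C(=O)O)C[C@@H]1C(C)=C | intermediate
20 | methyl (2R)-oxirane-2-carboxylate | COC(=O)[C@H]1CO1 | starting material
21 | methyl (2R)-2-hydroxypent-4-enoate | COC(=O)[C@H](O)CC=C | intermediate
22 | (3R)-2-methylhex-5-ene-2,3-diol | CC(C)(O)[C@H](O)CC=C | intermediate
23 | 2-[(1S,3R,4R)-4-ethenyl-4-methyl-3-(prop-1-en-2-yl)cyclohexyl]prop-2-enoic 2,4,6-trichlorobenzoic anhydride | C=C[C@@]1(C)CC[C@H](C(=C)C(=O)OC(=O)c2c(Cl)cc(Cl)cc2Cl)C[C@@H]1C(C)=C | intermediate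
24 | (3R)-2-hydroxy-2-methylhex-5-en-3-yl 2-[(1S,3R,4R)-4-ethenyl-4-methyl-3-(prop-1-en-2-yl)cyclohexyl]prop-2-enoate | C=C[C@@]1(C)CC[C@H](C(=C)C(=O)O[C@H](CC=C)C(C)(C)O)C[C@@H]1C(C)=C | intermediate
25 | (6R)-3-[(1S,3R,4R)-4-ethenyl-4-methyl-3-(prop-1-en-2-yl)cyclohexyl]-6-(2-hydroxypropan-2-yl)-5,6-dihydro-2H-pyran-2-one | C=C[C@@]1(C)CC[C@H](C2=CC[C@@H](OC2=O)C(C)(C)O)C[C@@H]1C(C)=C | intermediate
26 | (2Z,5R)-2-[(1S,3R,4R)-4-ethenyl-4-methyl-3-(prop-1-en-2-yl)cyclohexyl]-6-methylhept-2-ene-1,5,6-triol | C=C[C@@]1(C)CC[C@H](/C(=C/C[C@@H](O)C(C)(C)O)CO)C[C@@H]1C(C)=C | intermediate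
27 | (2Z,5R)-2-[(1S,3R,4R)-4-ethenyl-4-methyl-3-(prop-1-en-2-yl)cyclohexyl]-6-hydroxy-6-methylhept-2-ene-1,5-diyl diacetate | C=C[C@@]1(C)CC[C@H](/C(=C/C[C@@H](OC(C)=O)C(C)(C)O)COC(C)=O)C[C@@H]1C(=C)C | target

## Step count and least certain steps

Total step count: 20. Longest linear sequence: 18 (steps 1 to 14 and 17 to 20); steps 15 and 16 form the two-step side branch.

**Step 11 (key step, the one labelled as a new method).** Transmetalation has to occur within a large ring, so intermolecular allyl–allyl coupling, protodeboronation or hydride elimination from the π-allyl may outrun ring closure. Loss of geometry at the methyl-bearing allyl unit would also erode the C1/C6 relationship.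

Fallback by known chemistry, from 13 back to 16. The C–B bond of 13 is oxidised (NaBO3·4H2O, THF/H2O) to (2E,6S,8E)-6-{3-[(tert-butyldiphenylsilyl)oxy]prop-1-en-2-yl}-3,9-dimethyldeca-2,8-diene-1,10-diol F1. PBr3 and pyridine in Et2O at −20 °C give (2E,6S,8E)-1,10-dibromo-6-{3-[(tert-butyldiphenylsilyl)oxy]prop-1-en-2-yl}-3,9-dimethyldeca-2,8-diene F2. Reductive coupling of the two allylic bromide termini with Ni(CO)4 (DMF, 50 °C, slow addition), an established way to close 1,5-diene rings, gives tert-butyl({2-[(1S,3E,7E)-4,8-dimethylcyclodeca-3,7-dien-1-yl]prop-2-en-1-yl}oxy)diphenylsilane F3. Heating F3 (toluene, 160 °C, sealed tube) brings about the Cope rearrangement of this germacrene-type ring through the chair–chair arrangement with the side chain equatorial, and gives 16.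

**Step 18.** The ruthenium alkylidene formed at the terminal alkene may fail to engage the hindered, electron-poor 2-substituted acrylate. Dimerisation through the terminal alkene or alkene migration would then take over.

Fallback, from 17 and 21 back to 26, replacing the ester tether by a silicon tether and skipping steps 13, 14, 16, 17 and 19. Alcohol 17 with i-Pr2SiCl2 (excess) and imidazole gives chloro({2-[(1S,3R,4R)-4-ethenyl-4-methyl-3-(prop-1-en-2-yl)cyclohexyl]prop-2-en-1-yl}oxy)di(propan-2-yl)silane F4. Addition of 21 and imidazole gives methyl (2R)-2-{[({2-[(1S,3R,4R)-4-ethenyl-4-methyl-3-(prop-1-en-2-yl)cyclohexyl]prop-2-en-1-yl}oxy)di(propan-2-yl)silyl]oxy}pent-4-enoate F5. Ring-closing metathesis with the second-generation Grubbs catalyst (toluene, 80 °C), now onto an electron-richer allylic-ether alkene, gives the eight-membered methyl (4R,6Z)-7-[(1S,3R,4R)-4-ethenyl-4-methyl-3-(prop-1-en-2-yl)cyclohexyl]-2,2-di(propan-2-yl)-5,8-dihydro-4H-1,3,2-dioxasilocine-4-carboxylate F6; the ring again enforces the Z alkene. MeMgBr (THF, 0 °C) gives 2-{(4R,6Z)-7-[(1S,3R,4R)-4-ethenyl-4-methyl-3-(prop-1-en-2-yl)cyclohexyl]-2,2-di(propan-2-yl)-5,8-dihydro-4H-1,3,2-dioxasilocin-4-yl}propan-2-ol F7, and Bu4NF releases 26.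

**Step 8.** Regio- and geometric control may be lost at the π-allyl stage, the product boronate may couple with unreacted carbonate, or hydride elimination may give a 1,3-diene. The following step 9 also exposes the boronate to a hydride.

Fallback, from 10 back to 13, with the ester reduced before boron is introduced and a different borylation mechanism. i-Bu2AlH (CH2Cl2, −78 → 0 °C) reduces the enoate and cleaves the carbonate of 10 to (2E,6S)-6-{3-[(tert-butyldiphenylsilyl)oxy]prop-1-en-2-yl}-3,9-dimethyldeca-2,9-diene-1,8-diol F8. Et3SiCl and imidazole at −78 °C silylate the primary hydroxyl to give (5S,8E)-5-{3-[(tert-butyldiphenylsilyl)oxy]prop-1-en-2-yl}-2,8-dimethyl-10-[(triethylsilyl)oxy]deca-1,8-dien-3-ol F9. ClCO2Me and pyridine give (5S,8E)-5-{3-[(tert-butyldiphenylsilyl)oxy]prop-1-en-2-yl}-2,8-dimethyl-10-[(triethylsilyl)oxy]deca-1,8-dien-3-yl methyl carbonate F10. Copper-catalysed γ-selective borylation (CuCl, Xantphos, KOt-Bu, 11, THF, 0 °C), a formal SN2′ substitution with no enoate present, gives triethyl{[(2E,6S,8E)-6-{3-[(tert-butyldiphenylsilyl)oxy]prop-1-en-2-yl}-3,9-dimethyl-10-(4,4,5,5-tetramethyl-1,3,2-dioxaborolan-2-yl)deca-2,8-dien-1-yl]oxy}silane F11. Pyridinium p-toluenesulfonate in MeOH removes the triethylsilyl group and gives 13.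

**Step 1.** The heterogeneous lithiation may be incomplete or unselective: competing metalation at ring allylic positions, or at the C4 methine with erosion of enantiopurity.

Fallback, from 1 back to 6, with epoxidation first and an ene-type chlorination in place of metalation. mCPBA gives (4S)-1-methyl-4-(prop-1-en-2-yl)-7-oxabicyclo[4.1.0]heptane F12. Ca(OCl)2 with solid CO2 in CH2Cl2/H2O chlorinates the isopropenyl group with alkene transposition to (4S)-4-(3-chloroprop-1-en-2-yl)-1-methyl-7-oxabicyclo[4.1.0]heptane F13. KOAc in DMF gives 2-[(4S)-1-methyl-7-oxabicyclo[4.1.0]heptan-4-yl]prop-2-en-1-yl acetate F14. K2CO3 in MeOH gives 2-[(4S)-1-methyl-7-oxabicyclo[4.1.0]heptan-4-yl]prop-2-en-1-ol F15. TBDPSCl and imidazole then give 6.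

## Further compounds

F1 | step 11 | (2E,6S,8E)-6-{3-[(tert-butyldiphenylsilyl)oxy]prop-1-en-2-yl}-3,9-dimethyldeca-2,8-diene-1,10-diol | OC/C=C(\C)CC[C@@H](C/C=C(\C)CO)C(=C)CO[Si](c1ccccc1)(c1ccccc1)C(C)(C)C
F2 | step 11 | (2E,6S,8E)-1,10-dibromo-6-{3-[(tert-butyldiphenylsilyl)oxy]prop-1-en-2-yl}-3,9-dimethyldeca-2,8-diene | BrC/C=C(\C)CC[C@@H](C/C=C(\C)CBr)C(=C)CO[Si](c1ccccc1)(c1ccccc1)C(C)(C)C
F3 | step 11 | tert-butyl({2-[(1S,3E,7E)-4,8-dimethylcyclodeca-3,7-dien-1-yl]prop-2-en-1-yl}oxy)diphenylsilane | C1/C=C(\C)CC[C@@H](C/C=C(\C)C1)C(=C)CO[Si](c1ccccc1)(c1ccccc1)C(C)(C)C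
F4 | step 18 | chloro({2-[(1S,3R,4R)-4-ethenyl-4-methyl-3-(prop-1-en-2-yl)cyclohexyl]prop-2-en-1-yl}oxy)di(propan-2-yl)silane | C=C[C@@]1(C)CC[C@H](C(=C)CO[Si](Cl)(C(C)C)C(C)C)C[C@@H]1C(C)=C
F5 | step 18 | methyl (2R)-2-{[({2-[(1S,3R,4R)-4-ethenyl-4-methyl-3-(prop-1-en-2-yl)cyclohexyl]prop-2-en-1-yl}oxy)di(propan-2-yl)silyl]oxy}pent-4-enoate | C=C[C@@]1(C)CC[C@H](C(=C)CO[Si](C(C)C)(C(C)C)O[C@H](CC=C)C(=O)OC)C[C@@H]1C(C)=C
F6 | step 18 | methyl (4R,6Z)-7-[(1S,3R,4R)-4-ethenyl-4-methyl-3-(prop-1-en-2-yl)cyclohexyl]-2,2-di(propan-2-yl)-5,8-dihydro-4H-1,3,2-dioxasilocine-4-carboxylate | C=C[C@@]1(C)CC[C@H](/C2=C/C[C@H](C(=O)OC)O[Si](C(C)C)(C(C)C)OC2)C[C@@H]1C(C)=C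
F7 | step 18 | 2-{(4R,6Z)-7-[(1S,3R,4R)-4-ethenyl-4-methyl-3-(prop-1-en-2-yl)cyclohexyl]-2,2-di(propan-2-yl)-5,8-dihydro-4H-1,3,2-dioxasilocin-4-yl}propan-2-ol | C=C[C@@]1(C)CC[C@H](/C2=C/C[C@H](C(C)(C)O)O[Si](C(C)C)(C(C)C)OC2)C[C@@H]1C(C)=C
F8 | step 8 | (2E,6S)-6-{3-[(tert-butyldiphenylsilyl)oxy]prop-1-en-2-yl}-3,9-dimethyldeca-2,9-diene-1,8-diol | OC/C=C(\C)CC[C@@H](CC(O)C(C)=C)C(=C)CO[Si](c1ccccc1)(c1ccccc1)C(C)(C)C
F9 | step 8 | (5S,8E)-5-{3-[(tert-butyldiphenylsilyl)oxy]prop-1-en-2-yl}-2,8-dimethyl-10-[(triethylsilyl)oxy]deca-1,8-dien-3-ol | CC[Si](CC)(CC)OC/C=C(\C)CC[C@@H](CC(O)C(C)=C)C(=C)CO[Si](c1ccccc1)(c1ccccc1)C(C)(C)C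
F10 | step 8 | (5S,8E)-5-{3-[(tert-butyldiphenylsilyl)oxy]prop-1-en-2-yl}-2,8-dimethyl-10-[(triethylsilyl)oxy]deca-1,8-dien-3-yl methyl carbonate | CC[Si](CC)(CC)OC/C=C(\C)CC[C@@H](CC(OC(=O)OC)C(C)=C)C(=C)CO[Si](c1ccccc1)(c1ccccc1)C(C)(C)C
F11 | step 8 | triethyl{[(2E,6S,8E)-6-{3-[(tert-butyldiphenylsilyl)oxy]prop-1-en-2-yl}-3,9-dimethyl-10-(4,4,5,5-tetramethyl-1,3,2-dioxaborolan-2-yl)deca-2,8-dien-1-yl]oxy}silane | CC[Si](CC)(CC)OC/C=C(\C)CC[C@@H](C/C=C(\C)CB1OC(C)(C)C(C)(C)O1)C(=C)CO[Si](c1ccccc1)(c1ccccc1)C(C)(C)C
F12 | step 1 | (4S)-1-methyl-4-(prop-1-en-2-yl)-7-oxabicyclo[4.1.0]heptane | CC12CC[C@@H](CC1O2)C(C)=C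
F13 | step 1 | (4S)-4-(3-chloroprop-1-en-2-yl)-1-methyl-7-oxabicyclo[4.1.0]heptane | CC12CC[C@@H](CC1O2)C(=C)CCl
F14 | step 1 | 2-[(4S)-1-methyl-7-oxabicyclo[4.1.0]heptan-4-yl]prop-2-en-1-yl acetate | CC12CC[C@@H](CC1O2)C(=C)COC(C)=O
F15 | step 1 | 2-[(4S)-1-methyl-7-oxabicyclo[4.1.0]heptan-4-yl]prop-2-en-1-ol | CC12CC[C@@H](CC1O2)C(=C)CO
A1 | alternative 1 | 2-[(triisopropylsilyl)oxy]buta-1,3-diene | C=CC(=C)O[Si](C(C)C)(C(C)C)C(C)C
A2 | alternative 1 | ethyl (2E)-3-methyl-4-oxobut-2-enoate | CCOC(=O)/C=C(\C)C=O
A3 | alternative 1 | ethyl trans-6-formyl-6-methyl-3-[(triisopropylsilyl)oxy]cyclohex-3-ene-1-carboxylate | O=C[C@@]1(C)CC=C(O[Si](C(C)C)(C(C)C)C(C)C)C[C@@H]1C(=O)OCC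
A4 | alternative 2 | 2-[(1S,3R,4R)-4-ethenyl-4-methyl-3-(prop-1-en-2-yl)cyclohexyl]-1-methoxybuta-1,3-diene, methoxy trans to the vinyl arm | C=C[C@@]1(C)CC[C@H](C(\C=C)=C/OC)C[C@@H]1C(C)=C
A5 | alternative 2 | 2-methyl-2-[(triethylsilyl)oxy]propanal | CC(C)(C=O)O[Si](CC)(CC)CC
A6 | alternative 2 | cis-(6R)-3-[(1S,3R,4R)-4-ethenyl-4-methyl-3-(prop-1-en-2-yl)cyclohexyl]-2-methoxy-6-{2-[(triethylsilyl)oxy]propan-2-yl}-5,6-dihydro-2H-pyran | C=C[C@@]1(C)CC[C@H](C2=CC[C@@H](O[C@@H]2OC)C(C)(C)O[Si](CC)(CC)CC)C[C@@H]1C(C)=C
A7 | alternative 3 | (3R)-2-hydroxy-2-methylhex-5-en-3-yl 2-[(1S,3R,4R)-4-ethenyl-4-methyl-3-(prop-1-en-2-yl)cyclohexyl]prop-2-enoate | C=C[C@@]1(C)CC[C@H](C(=C)C(=O)O[C@H](CC=C)C(C)(C)O)C[C@@H]1C(C)=C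
A8 | alternative 3 | (6R)-3-[(1S,3R,4R)-4-ethenyl-4-methyl-3-(prop-1-en-2-yl)cyclohexyl]-6-(2-hydroxypropan-2-yl)-5,6-dihydro-2H-pyran-2-one | C=C[C@@]1(C)CC[C@H](C2=CC[C@@H](OC2=O)C(C)(C)O)C[C@@H]1C(C)=C
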